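A direct plan would build ring C last from a chalcone: syringaldehyde A1 would be methoxylated at C2 to 4-hydroxy-2,3,5-trimethoxybenzaldehyde A2, A2 would be condensed with 1-(2,6-dihydroxy-4-methoxyphenyl)ethanone A3 to chalcone A4, A4 would be closed to flavanone A5, and A5 would be dehydrogenated with iodine in DMSO. Its weakest steps would be the C–H methoxylation of A1 meta to the phenol, for which no dependable method exists; the aldol condensation of A2 with A3, in which base would deactivate the formyl group through the para-phenoxide and acid would invite early ring closure; and the oxidation of A5, in which hot iodine would meet two electron-rich free phenols.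

The route rests on the C2–C1' bond, formed last between two intact halves. It exploits that C1' of ring B lies para to the free 4'-OH, whose two ortho positions carry methoxy groups, so that unfunctionalised 2,3,6-trimethoxyphenol should react there, and that C2 and C4 of ring C both bear oxygen, so that a coumarin can stand in for the chromone. Rings A and C are carried as a 4-methoxycoumarin; activation of its lactone carbonyl makes C2 a benzopyrylium electrophile for the phenol's para C–H, and the 4-methoxyflavylium salt formed is hydrolysed to the C4 carbonyl. One redox-neutral operation joins the rings at the flavone oxidation level; no formylated ring B, aldol step or oxidative ring closure remains.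

Key step: step 4

Remark: the target has no stereocentre, so every selectivity question of the route is regiochemical; 2,3,6-trimethoxyphenol is made rather than bought.

Step 1
Reactants: 1 1,2,4-trimethoxybenzene
Product: 4 2,3,6-trimethoxyphenol, via aryllithium 2 (not isolated), via lithium arylborate 3 (not isolated)
Conditions: n-BuLi (1.1 equiv), THF, 0 °C → rt, 2 h; B(OMe)3 (1.5 equiv), −78 °C → rt; AcOH (1.5 equiv), 30% aq. H2O2 (1.5 equiv), 0 °C → rt
Reagents that add atoms: hydrogen peroxide, OO
Why: Directed ortho-metalation should take place at C3 of 1, the only ring position flanked by two methoxy groups, and borylation followed by boronate oxidation (1,2-shift of the aryl group from boron to oxygen) replaces C–Li by C–OH, which gives a phenol whose para position is free and whose two ortho positions are blocked.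

Step 2
Reactants: 5 1-(2,6-dihydroxy-4-methoxyphenyl)ethan-1-one
Product: 7 4,5-dihydroxy-7-methoxy-2H-chromen-2-one, via keto ester 6 (not isolated)
Conditions: NaH (5 equiv), (EtO)2CO (8 equiv), toluene, 110 °C, 6 h; then H2O, 2 M HCl to pH 1
Reagents that add atoms: diethyl carbonate, CCOC(=O)OCC
Why: Claisen-type C-acylation of the ketone enolate by diethyl carbonate and lactonisation of keto ester 6 through an ortho-phenoxide is the standard 4-hydroxycoumarin synthesis from 2-hydroxyacetophenones, and because the two ortho-hydroxyl groups of 5 are equivalent either closure gives the same 5-hydroxy-7-methoxy pattern, while the aqueous base formed on quenching cleaves any aryl ethyl carbonate.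

Step 3
Reactants: 7 4,5-dihydroxy-7-methoxy-2H-chromen-2-one
Product: 8 5-hydroxy-4,7-dimethoxy-2H-chromen-2-one
Conditions: MeOH, conc. H2SO4 (0.3 equiv), reflux, 12 h, 3 Å molecular sieves in a Soxhlet thimble
Reagents that add atoms: methanol, CO
Why: Fischer-type acid-catalysed etherification of the vinylogous carboxylic acid (addition of methanol at C4 of the protonated 4-hydroxycoumarin, then loss of water) gives the thermodynamically preferred 4-methoxycoumarin, while the phenolic 5-OH and the lactone are inert to acidic methanol, and it fixes the C4 oxygen as an ether so that only the C2 oxygen remains a carbonyl that can be activated.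

Step 4
Reactants: 8 5-hydroxy-4,7-dimethoxy-2H-chromen-2-one; 4 2,3,6-trimethoxyphenol
Product: 11 5-hydroxy-2-(4-hydroxy-2,3,5-trimethoxyphenyl)-7-methoxy-4H-chromen-4-one, via 2-chlorobenzopyrylium salt 9 (not isolated), via 4-methoxyflavylium salt 10 (not isolated)
Conditions: POCl3 (3 equiv), ZnCl2 (1.0 equiv), ClCH2CH2Cl, 60 °C, 30 min; then 4 (1.05 equiv), 70 °C, 4 h; then ice–H2O/MeCN, 50 °C, 1 h
Reagents that add atoms: water, O
Why: Proposed new method: the lactone carbonyl oxygen of 8, made nucleophilic by the donors at C4, C5 and C7, is phosphorylated by POCl3 and replaced by chloride to give the 2-chlorobenzopyrylium ion 9, the para carbon of phenol 4 adds to C2 (the alpha position of the pyrylium ion), loss of a proton and of chloride gives the 4-methoxyflavylium ion 10, and on work-up water adds at C4 with loss of methanol to reveal the chromone carbonyl of 11. The closest known reaction type is the POCl3/ZnCl2 condensation of coumarins, chromones and xanthones with phenols, phenol ethers and dialkylanilines to 2-aryl- and 4-arylbenzopyrylium and 9-arylxanthylium salts; new is the 4-alkoxycoumarin as substrate, which makes the flavylium salt a masked flavone and the step a coumarin-to-flavone transposition. No ring is closed and no stereocentre is formed: the step makes the C2–C1' bond between the preformed rings C and B. On the electrophile, attack must go to C2 and not to C4, which is secured because C2 carries the chloride leaving group and little donor stabilisation whereas C4 is deactivated by its methoxy group and shielded by the peri 5-OH; on the nucleophile, C4 of 4 must react and not C5, which is secured because both positions ortho to the hydroxyl group are blocked, C4 is para to the free hydroxyl group, and C5 is para only to the 2-methoxy group, which its two neighbours twist out of conjugation. O-Arylation is not a dead end, since a 2-aryloxybenzopyrylium ion is itself an activated lactone that returns to 9, while C-arylation becomes irreversible when 10 loses its 4'-OH proton to form a neutral quinoidal base. The medium is that of the Grover–Shah–Shah xanthone synthesis, which polyphenols and aryl methyl ethers tolerate, and it contains no oxidant, so the electron-rich free phenols are not at risk.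

**Compound list**
1 | 1,2,4-trimethoxybenzene | COc1ccc(OC)c(OC)c1 | starting material
2 | (2,3,6-trimethoxyphenyl)lithium | [Li]c1c(OC)ccc(OC)c1OC | intermediate
3 | lithium trimethoxy(2,3,6-trimethoxyphenyl)borate | [Li+].CO[B-](OC)(OC)c1c(OC)ccc(OC)c1OC | intermediate
4 | 2,3,6-trimethoxyphenol | COc1ccc(OC)c(OC)c1O | intermediate
5 | 1-(2,6-dihydroxy-4-methoxyphenyl)ethan-1-one | CC(=O)c1c(O)cc(OC)cc1O | starting material
6 | ethyl 3-(2,6-dihydroxy-4-methoxyphenyl)-3-oxopropanoate | CCOC(=O)CC(=O)c1c(O)cc(OC)cc1O | intermediate
7 | 4,5-dihydroxy-7-methoxy-2H-chromen-2-one | COc1cc(O)c2c(O)cc(=O)oc2c1 | intermediate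
8 | 5-hydroxy-4,7-dimethoxy-2H-chromen-2-one | COc1cc(O)c2c(OC)cc(=O)oc2c1 | intermediate
9 | 2-chloro-5-hydroxy-4,7-dimethoxychromenylium dichlorophosphate | COc1cc(O)c2c(OC)cc(Cl)[o+]c2c1.[O-]P(=O)(Cl)Cl | intermediate
10 | 5-hydroxy-2-(4-hydroxy-2,3,5-trimethoxyphenyl)-4,7-dimethoxychromenylium dichlorophosphate | COc1cc(O)c2c(OC)cc(-c3cc(OC)c(O)c(OC)c3OC)[o+]c2c1.[O-]P(=O)(Cl)Cl | intermediate
11 | 5-hydroxy-2-(4-hydroxy-2,3,5-trimethoxyphenyl)-7-methoxy-4H-chromen-4-one | COc1cc(O)c2c(=O)cc(-c3cc(OC)c(O)c(OC)c3OC)oc2c1 | target

Total step count: 4. Longest linear sequence: 3 steps (5 → 7 → 8 → 11); the branch 1 → 4 is one step.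

Steps most likely to fail:

1. Step 4 (proposed new method). The phenol may attack C4 of the activated coumarin with loss of methanol, which leads into the 4-arylcoumarin series. The 4-O-methyl group may be lost to chloride before the C–C bond forms, 8 may condense with itself through its nucleophilic C3, or the free phenols may be phosphorylated. The fallback uses known chemistry, sets out from 5 and 4, and returns at 11. Compound 5 would be condensed with N,N-dimethylformamide dimethyl acetal to (E)-1-(2,6-dihydroxy-4-methoxyphenyl)-3-(dimethylamino)prop-2-en-1-one F1, which aqueous HCl would close to 5-hydroxy-7-methoxy-4H-chromen-4-one F2. Benzylation (BnBr, K2CO3, DMF, 70 °C) would give 5-(benzyloxy)-7-methoxy-4H-chromen-4-one F3. In parallel, 4 would be iodinated para to its hydroxyl group with N-iodosuccinimide to 4-iodo-2,3,6-trimethoxyphenol F4 and benzylated to 1-(benzyloxy)-4-iodo-2,3,6-trimethoxybenzene F5. F3 would be zincated at C2 with TMP2Zn·2MgCl2·2LiCl (0.6 equiv; TMP = 2,2,6,6-tetramethylpiperidide) in THF at −30 °C to bis[5-(benzyloxy)-7-methoxy-4-oxo-4H-chromen-2-yl]zinc F6. The magnesium chloride bound at the carbonyl oxygen should direct the base to the more acidic C2–H; the Lewis-acid-free base TMPZnCl·LiCl would be avoided because it is expected to metalate C3. Negishi coupling of F6 with two equivalents of F5 (Pd(dba)2, tri(2-furyl)phosphine, THF, 50 °C) would give 5-(benzyloxy)-2-[4-(benzyloxy)-2,3,5-trimethoxyphenyl]-7-methoxy-4H-chromen-4-one F7, and hydrogenolysis (H2, Pd/C, EtOAc, rt) would give 11.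

2. Step 2. C-Acylation may stay incomplete, because the twofold phenoxide of 5 is a poor carbon acid and its sodium salt is sparingly soluble, so that O-ethoxycarbonylation takes over. The fallback sets out from 5 and returns at 7. One hydroxyl group would be masked first: BnBr (1.05 equiv) and K2CO3 in acetone would give 1-[2-(benzyloxy)-6-hydroxy-4-methoxyphenyl]ethan-1-one F8, the second, chelated hydroxyl group reacting much more slowly. The same NaH/diethyl carbonate condensation, now needing only a dianion, would give 5-(benzyloxy)-4-hydroxy-7-methoxy-2H-chromen-2-one F9, and hydrogenolysis (H2, Pd/C) would give 7.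

3. Step 3. The etherification may stop short against the water equilibrium, slowed by the hydrogen bond from 5-OH, or methylation may occur at the lactone oxygen; the resulting 2-methoxychromone isomer would direct the key step to C4. The fallback sets out from 7 and returns at 8. It forms the O–CH3 bond instead of the C4–O bond: K2CO3 (1.0 equiv) and Me2SO4 (1.0 equiv) in acetone at rt would alkylate the anion of the far more acidic 4-enol and leave the phenolic 5-OH untouched. It makes no new compound (F0).

Further compounds
F1 | step 4 | (E)-1-(2,6-dihydroxy-4-methoxyphenyl)-3-(dimethylamino)prop-2-en-1-one | CN(C)/C=C/C(=O)c1c(O)cc(OC)cc1O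
F2 | step 4 | 5-hydroxy-7-methoxy-4H-chromen-4-one | COc1cc(O)c2c(=O)ccoc2c1
F3 | step 4 | 5-(benzyloxy)-7-methoxy-4H-chromen-4-one | COc1cc(OCc2ccccc2)c2c(=O)ccoc2c1
F4 | step 4 | 4-iodo-2,3,6-trimethoxyphenol | COc1cc(I)c(OC)c(OC)c1O
F5 | step 4 | 1-(benzyloxy)-4-iodo-2,3,6-trimethoxybenzene | COc1cc(I)c(OC)c(OC)c1OCc1ccccc1
F6 | step 4 | bis[5-(benzyloxy)-7-methoxy-4-oxo-4H-chromen-2-yl]zinc | COc1cc(OCc2ccccc2)c2c(=O)cc([Zn]c3cc(=O)c4c(OCc5ccccc5)cc(OC)cc4o3)oc2c1
F7 | step 4 | 5-(benzyloxy)-2-[4-(benzyloxy)-2,3,5-trimethoxyphenyl]-7-methoxy-4H-chromen-4-one | COc1cc(OCc2ccccc2)c2c(=O)cc(-c3cc(OC)c(OCc4ccccc4)c(OC)c3OC)oc2c1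
F8 | step 2 | 1-[2-(benzyloxy)-6-hydroxy-4-methoxyphenyl]ethan-1-one | CC(=O)c1c(O)cc(OC)cc1OCc1ccccc1
F9 | step 2 | 5-(benzyloxy)-4-hydroxy-7-methoxy-2H-chromen-2-one | COc1cc(OCc2ccccc2)c2c(O)cc(=O)oc2c1
F0 | step 3 | none | none
A1 | direct plan | syringaldehyde (4-hydroxy-3,5-dimethoxybenzaldehyde) | COc1cc(C=O)cc(OC)c1O
A2 | direct plan | 4-hydroxy-2,3,5-trimethoxybenzaldehyde | COc1cc(C=O)c(OC)c(OC)c1O
A3 | direct plan | 1-(2,6-dihydroxy-4-methoxyphenyl)ethanone | CC(=O)c1c(O)cc(OC)cc1O
A4 | direct plan | (E)-1-(2,6-dihydroxy-4-methoxyphenyl)-3-(4-hydroxy-2,3,5-trimethoxyphenyl)prop-2-en-1-one | COc1cc(O)c(C(=O)/C=C/c2cc(OC)c(O)c(OC)c2OC)c(O)c1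
A5 | direct plan | 5-hydroxy-2-(4-hydroxy-2,3,5-trimethoxyphenyl)-7-methoxychroman-4-one (racemic at C2) | COc1cc(O)c2C(=O)CC(Oc2c1)c1cc(OC)c(O)c(OC)c1OC
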